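## The problem

The target 19 is a planar, achiral flavone: benzo ring A is fused to pyranone ring C, and a 2,4-dihydroxyphenyl ring B sits on C2. There is no stereocentre, so every difficulty is one of regiochemistry and of telling oxygens apart. Ring A carries no hydrogen: C5, C6, C7 and C8 bear four contiguous oxygens, C8a bears O1 and C4a bears the carbonyl carbon C4. Of the seven peripheral oxygens, four are methyl ethers (C3, C6, C7, C8) and three are free phenols (C5, C2', C4'). Late methylation or demethylation cannot distinguish these reliably, so the pattern must come from the building blocks and from one protecting group that leaves under neutral conditions. The C3 methoxy group lies on the carbon between C2 and the C4 carbonyl, a position that the usual acetophenone-plus-benzoate condensations leave as C–H. The electron-rich rings are open to oxidation and electrophilic halogenation, and the pyranone can be opened at C2 by hot alkoxide, so the phenols stay masked to the end and strongly basic, hot steps are avoided after ring closure. The enabling feature is that C2=C3, flanked by O1 and C4=O, has the oxidation level of an aryl alkynyl ketone. In that ring-opened form the C5 oxygen and the future O1 are two equivalent ether oxygens ortho to the acyl carbon of a mirror-symmetric ring A. Attack of either one on the alkyne carbon bound to ring B, triggered by an iodine electrophile, closes ring C and leaves iodine on C3.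

## Retrosynthesis

**19 to 18.** The last cut goes through the three O–benzyl bonds at O5, O2' and O4'. Benzyl is preferred to methyl, because a 5-methoxy group would need a demethylation selective against the C6 and C3 methoxy groups. It is preferred to silyl or acetal groups, which would not survive organolithium, ICl and basic alkylation alike. Compound 18 differs from 19 only by three benzyl groups. The forward step is a hydrogenolysis that must spare the C2=C3 bond and four methyl ethers.

**18 to 17 to 14.** The C3–OCH3 unit is cut first at O–CH3, giving flavonol 17, whose only free hydroxyl is the one to be methylated. It is then cut at C3–O, giving the 3-iodoflavone 14. Forward, C–I becomes C–OH through the magnesium compound 15 and the boronate 16. A direct copper-mediated exchange of iodide for methoxide would save one step. It would, however, expose a doubly flanked α-iodo enone to hot basic methanol, where attack at C2 and reduction of the C–I bond are to be feared. The metalation–borylation–oxidation sequence stays at or below room temperature and ends in a methylation with no selectivity question.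

**14 to 13.** This is the strategic cut. O1–C2 and C3–I are broken together, which opens ring C and returns C2–C3 to a triple bond. Against cuts that form C4a–C4 or C2–C1', it has the merit that the heteroatom handle on C3 appears in the ring-forming event itself. Ynone 13 has one ring fewer and a symmetric ring A with two identical ortho benzyloxy groups, so the question of which oxygen becomes O1 disappears. The forward step asks ICl to activate the alkyne, a ring A ether oxygen to attack the carbon next to ring B, and chloride to remove the benzyl group from the oxonium ion.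

**13 to 12 to 7 and 10.** The C4–C3 bond is cut at the alcohol oxidation level. Propargylic alcohol 12 comes from aldehyde 7 and the lithium acetylide 11 of alkyne 10. Acylation of 10 with a ring A acid chloride would reach 13 directly but needs the benzoic acid and a palladium/copper coupling. The aldehyde comes straight from a formylation. The cut divides the molecule into two halves of similar size. The forward steps are a 1,2-addition to a hindered, non-enolisable aldehyde and a mild oxidation that leaves the alkyne alone.

**7 to 6 to 4.** The two O–benzyl bonds of 7 are cut to give dihydroxy aldehyde 6, and the ring–CHO bond of 6 is cut to give resorcinol 4 (forward through iminium salt 5). Formylation comes before benzylation because the free resorcinol is the most nucleophilic form. Compound 4 has a single ring hydrogen, so there is no regiochemical choice, and the two hydrogen bonds in 6 make it easier to handle than 4.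

**4 to 3 to 2 to 1.** The two phenolic C–O bonds are traced back to C–B bonds in bis-boronate 3, to C–Br bonds in dibromide 2, and to 1,2,3-trimethoxybenzene 1. The innate selectivity of electrophilic substitution of 1 puts both bromine atoms where the oxygens are needed and leaves the position between them free for the formyl carbon. The forward steps are a double bromination, a double Miyaura borylation and an oxidation.

**10 to 9 to 8.** The alkyne of 10 is cut at its terminal carbon, a one-carbon homologation of aldehyde 9. Compound 9 is the dibenzyl ether of 2,4-dihydroxybenzaldehyde 8.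

## Roads not taken

**Alternative 1:** Carbonylative three-component annulation.
- Cut: C4a–C4, C4–C3 and O1–C2 at once.
- Forward: 2-iodo-4,5,6-trimethoxybenzene-1,3-diol A1 (from 4 by iodination), carbon monoxide and alkyne 10 would be joined by PdCl2(PPh3)2 in diethylamine. The sequence is oxidative addition, CO insertion, acylation of the alkyne and amine-mediated closure to 2-[2,4-bis(benzyloxy)phenyl]-5-hydroxy-6,7,8-trimethoxy-4H-chromen-4-one A2.
- Merits: three bonds form in one operation. Compounds 4 and 10 are used directly, so formylation, ring A benzylation, acetylide addition and alcohol oxidation all fall away. The flavone skeleton is reached in fewer steps than in the chosen plan, and the C5 hydroxyl needs no protecting group.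
- Weak points: A1 is a very electron-rich, di-ortho-substituted aryl iodide with two free phenols. Oxidative addition to zerovalent palladium is slow for such a ring, and direct alkynylation without CO, followed by closure to a benzofuran, competes. More seriously, A2 has hydrogen at C3. The oxygen would then have to be introduced on an advanced intermediate with a free, chelated C5 hydroxyl, which means protection, C3 metalation or epoxidation, and methylation.
- Comparison: this road is shorter to the skeleton. The chosen plan spends two extra steps (addition, oxidation) on the ynone but gains the C3 handle in the ring closure. It also keeps all phenols masked during the C3 chemistry.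

**Alternative 2:** Coumarin-to-flavone acyl transfer.
- Cut: the C4a–C4 bond.
- Forward: 3-(benzyloxy)-2-bromo-4,5,6-trimethoxyphenol A3 would be attached through its oxygen to C4 of a 3-methoxycoumarin built from ring B, giving 7-(benzyloxy)-4-[3-(benzyloxy)-2-bromo-4,5,6-trimethoxyphenoxy]-3-methoxy-2H-chromen-2-one A4. Bromine–magnesium exchange with iPrMgCl·LiCl would give an arylmagnesium that attacks the lactone carbonyl, closes ring C and expels the 2'-phenoxide. The product is 5-(benzyloxy)-2-[4-(benzyloxy)-2-hydroxyphenyl]-3,6,7,8-tetramethoxy-4H-chromen-4-one A5.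
- Merits: the C3 methoxy group is in place before ring C exists. No late C3 chemistry is needed, and only two benzyl ethers remain to be removed.
- Weak points: the symmetry of ring A is lost. A3 carries bromine, one benzyl ether and one free hydroxyl on a pentaoxygenated ring, so it needs a desymmetrisation that the chosen plan avoids. The aryl ether bond to C4 of the coumarin joins a di-ortho-substituted phenol to a carbon deactivated by the neighbouring methoxy group. The ring-forming acyl transfer has no close precedent for a hexasubstituted aryl nucleophile.
- Comparison: the endgame is better than in the chosen plan. Against that, the chosen plan sets a ring closure of a known reaction type and a ring A that stays symmetric until the moment it cyclises.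

**Alternative 3:** Mentzer condensation.
- Cut: C4a–C4 and O1–C2.
- Forward: resorcinol 4 would be heated neat with ethyl 3-[2,4-bis(benzyloxy)phenyl]-2-methoxy-3-oxopropanoate A6 (racemic). Transesterification, C-acylation and dehydration would give 2-[2,4-bis(benzyloxy)phenyl]-5-hydroxy-3,6,7,8-tetramethoxy-4H-chromen-4-one A7.
- Merits: it is by far the shortest road. The 3-methoxy group and the free C5 hydroxyl arrive with the ring, the single nucleophilic carbon of 4 leaves no regiochemical doubt, and one hydrogenolysis would finish the synthesis. In step count and in avoiding all C3 functionalisation it is superior to the chosen plan.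
- Weak points: the key step is a melt reaction far above 200 °C. It would involve an air-sensitive pentaoxygenated phenol, two benzyl ethers and an α-alkoxy β-keto ester that can undergo retro-Claisen cleavage or close through its ketone to a 4-arylcoumarin. The reaction is dependable mainly for phloroglucinol-type phenols and simple keto esters.
- Comparison: the chosen plan is longer. What it offers in return is that every bond is made between −78 and 90 °C by a reaction with precedent on polyoxygenated arenes, and that ring A is protected before any demanding step.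

Key step: step 10

Remark: species made with one reagent and consumed by the next reagent in the same flask are numbered as intermediates. Short-lived species within the action of a single reagent (for example the benzyl oxonium ion of step 10) are described in the Why line only. Compounds 1 and 8 and all reagents are taken to be commercial.

## Route

Step 1
Reactants: 1 1,2,3-trimethoxybenzene
Product: 2 1,5-dibromo-2,3,4-trimethoxybenzene
Conditions: NBS (2.1 equiv), MeCN, 0 °C to rt
Reagents that add atoms: N-bromosuccinimide, O=C1CCC(=O)N1Br
Why: Electrophilic aromatic bromination; C4 and C6 of 1 are each ortho to one outer methoxy group and para to the other, whereas C5 is para only to the central, twisted methoxy group, so both bromine atoms should enter at C4 and C6 and leave the hydrogen between them.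

Step 2
Reactants: 2 1,5-dibromo-2,3,4-trimethoxybenzene
Product: 3 2,2'-(4,5,6-trimethoxy-1,3-phenylene)bis(4,4,5,5-tetramethyl-1,3,2-dioxaborolane)
Conditions: B2pin2 (2.5 equiv), PdCl2(dppf) (5 mol%), KOAc, 1,4-dioxane, 90 °C
Reagents that add atoms: bis(pinacolato)diboron, CC1(C)OB(OC1(C)C)B1OC(C)(C)C(C)(C)O1
Why: Miyaura borylation; each C–Br bond has only one ortho substituent, and acetate-assisted transmetalation on divalent palladium should convert both bromides without touching the methyl ethers.

Step 3
Reactants: 3 2,2'-(4,5,6-trimethoxy-1,3-phenylene)bis(4,4,5,5-tetramethyl-1,3,2-dioxaborolane)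
Product: 4 4,5,6-trimethoxybenzene-1,3-diol
Conditions: KHSO5 (as 2KHSO5·KHSO4·K2SO4), acetone/H2O, 0 °C, argon; then aq NaHSO3
Reagents that add atoms: potassium peroxymonosulfate, [K+].[O-]S(=O)(=O)OO
Why: Oxidation of arylboronates by 1,2-shift of the aryl group from boron to peroxide oxygen, followed by hydrolysis of the borate; the reaction is fast at 0 °C, which keeps the electron-rich resorcinol 4 in contact with oxidant only briefly, and 4 is used at once.

Step 4
Reactants: 4 4,5,6-trimethoxybenzene-1,3-diol
Product: 6 2,6-dihydroxy-3,4,5-trimethoxybenzaldehyde, via the aryl iminium chloride 5 (not isolated)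
Conditions: POCl3, DMF, EtOAc, 0 °C to rt; then H2O, 50 °C
Reagents that add atoms: N,N-dimethylformamide, CN(C)C=O (formyl carbon; NMe2 group of 5); phosphoryl chloride, O=P(Cl)(Cl)Cl (chloride of 5); water, O (carbonyl oxygen of 6)
Why: Vilsmeier–Haack formylation; 4 has a single ring hydrogen, flanked by both hydroxyl groups and para to the central methoxy group, so the chloroiminium ion can attack only there, and hydrolysis of 5 releases an aldehyde held by two hydrogen bonds.

Step 5
Reactants: 6 2,6-dihydroxy-3,4,5-trimethoxybenzaldehyde
Product: 7 2,6-bis(benzyloxy)-3,4,5-trimethoxybenzaldehyde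
Conditions: BnBr (2.5 equiv), K2CO3, DMF, 60 °C
Reagents that add atoms: benzyl bromide, BrCc1ccccc1
Why: Williamson etherification of both phenols; the hydrogen-bonded hydroxyl groups call for DMF and gentle heating, and the aldehyde has no α-hydrogen that could interfere.

Step 6
Reactants: 8 2,4-dihydroxybenzaldehyde
Product: 9 2,4-bis(benzyloxy)benzaldehyde
Conditions: BnBr (2.3 equiv), K2CO3, DMF, 60 °C
Reagents that add atoms: benzyl bromide, BrCc1ccccc1
Why: Williamson etherification; routine double O-benzylation of a resorcinol aldehyde.

Step 7
Reactants: 9 2,4-bis(benzyloxy)benzaldehyde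
Product: 10 2,4-bis(benzyloxy)-1-ethynylbenzene
Conditions: dimethyl (1-diazo-2-oxopropyl)phosphonate, K2CO3, MeOH/THF, 0 °C to rt
Reagents that add atoms: dimethyl (1-diazo-2-oxopropyl)phosphonate, CC(=O)C(=[N+]=[N-])P(=O)(OC)OC
Why: Seyferth–Gilbert homologation with the Ohira–Bestmann reagent; methanolysis frees the diazomethylphosphonate anion, which olefinates the aldehyde, and the diazoalkene loses N2 and rearranges by 1,2-shift to the terminal alkyne under conditions that benzyl ethers tolerate.

Step 8
Reactants: 10 2,4-bis(benzyloxy)-1-ethynylbenzene; 7 2,6-bis(benzyloxy)-3,4,5-trimethoxybenzaldehyde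
Product: 12 racemic 1-[2,6-bis(benzyloxy)-3,4,5-trimethoxyphenyl]-3-[2,4-bis(benzyloxy)phenyl]prop-2-yn-1-ol, via the lithium acetylide 11 (not isolated)
Conditions: n-BuLi (1.05 equiv), THF, −78 °C; then 7, −78 to 0 °C; aq NH4Cl
Reagents that add atoms: n-butyllithium, [Li]CCCC (lithium of 11)
Why: 1,2-Addition of a lithium acetylide to a non-enolisable aryl aldehyde; the carbinol centre forms as a racemate, which does not matter because step 9 removes it.

Step 9
Reactants: 12 racemic 1-[2,6-bis(benzyloxy)-3,4,5-trimethoxyphenyl]-3-[2,4-bis(benzyloxy)phenyl]prop-2-yn-1-ol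
Product: 13 1-[2,6-bis(benzyloxy)-3,4,5-trimethoxyphenyl]-3-[2,4-bis(benzyloxy)phenyl]prop-2-yn-1-one
Conditions: activated MnO2 (excess), CH2Cl2, rt
Reagents that add atoms: none
Why: MnO2 oxidation of an alcohol that is both benzylic and propargylic; the neutral heterogeneous conditions leave the alkyne, the benzyl ethers and the electron-rich rings untouched.

Step 10
Reactants: 13 1-[2,6-bis(benzyloxy)-3,4,5-trimethoxyphenyl]-3-[2,4-bis(benzyloxy)phenyl]prop-2-yn-1-one
Product: 14 5-(benzyloxy)-2-[2,4-bis(benzyloxy)phenyl]-3-iodo-6,7,8-trimethoxy-4H-chromen-4-one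
Conditions: ICl (1.2 equiv), CH2Cl2, −78 °C; aq Na2S2O3
Reagents that add atoms: iodine monochloride, ClI
Why: ICl transfers an iodonium equivalent to the triple bond, and the positive charge develops on the alkyne carbon attached to ring B, where the 2'- and 4'-benzyloxy groups stabilise it. One of the two equivalent ortho benzyloxy oxygens of ring A attacks this carbon anti to iodine in a 6-endo-dig closure of ring C, which forms O1–C2 and places iodine on C3. Chloride then removes the benzyl group from the oxonium ion by substitution at the benzylic carbon, giving 14 and benzyl chloride. The closest known reaction type is the ICl-induced cyclisation of 2-alkoxyaryl alkynyl ketones to 3-iodochromones with loss of the O-alkyl group. No stereocentre is formed. The choice between the two ring A oxygens is moot because the mirror symmetry of ring A makes them identical, and the one not used stays as the protected C5 hydroxyl. The 5-endo attack of the 2'-benzyloxy oxygen would place positive charge on the carbon next to the carbonyl and is electronically disfavoured. Iodination of ring B is held back by the low temperature, by near-stoichiometric ICl and by conjugation of ring B with the electron-poor ynone.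

Step 11
Reactants: 14 5-(benzyloxy)-2-[2,4-bis(benzyloxy)phenyl]-3-iodo-6,7,8-trimethoxy-4H-chromen-4-one
Product: 17 5-(benzyloxy)-2-[2,4-bis(benzyloxy)phenyl]-3-hydroxy-6,7,8-trimethoxy-4H-chromen-4-one, via the flavon-3-ylmagnesium chloride 15 (not isolated), via the dimethyl flavon-3-ylboronate 16 (not isolated)
Conditions: iPrMgCl·LiCl (1.1 equiv), THF, −40 °C; B(OMe)3, −40 to 0 °C; then AcOH, 30% aq H2O2, 0 °C to rt
Reagents that add atoms: isopropylmagnesium chloride–lithium chloride, CC(C)[Mg]Cl.[Li+].[Cl-] (MgCl of 15); trimethyl borate, COB(OC)OC (B(OMe)2 of 16); hydrogen peroxide, OO (C3 oxygen of 17)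
Why: Iodine–magnesium exchange of an alkenyl iodide activated by the adjacent carbonyl, borylation of the alkenylmagnesium and oxidation of the C–B bond; exchange at −40 °C should outrun addition to the vinylogous ester carbonyl, and C3-metalated flavones are known to be borylated and oxidised to flavonols.

Step 12
Reactants: 17 5-(benzyloxy)-2-[2,4-bis(benzyloxy)phenyl]-3-hydroxy-6,7,8-trimethoxy-4H-chromen-4-one
Product: 18 5-(benzyloxy)-2-[2,4-bis(benzyloxy)phenyl]-3,6,7,8-tetramethoxy-4H-chromen-4-one
Conditions: MeI (3 equiv), K2CO3, acetone, reflux
Reagents that add atoms: iodomethane, CI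
Why: Williamson methylation of the acidic flavonol hydroxyl; it is the only free hydroxyl in 17, so no selectivity is needed.

Step 13
Reactants: 18 5-(benzyloxy)-2-[2,4-bis(benzyloxy)phenyl]-3,6,7,8-tetramethoxy-4H-chromen-4-one
Product: 19 2-(2,4-dihydroxyphenyl)-5-hydroxy-3,6,7,8-tetramethoxy-4H-chromen-4-one (5,2',4'-trihydroxy-3,6,7,8-tetramethoxyflavone)
Conditions: H2 (1 atm), 10% Pd/C, EtOAc/MeOH, rt
Reagents that add atoms: none
Why: Catalytic hydrogenolysis of three aryl benzyl ethers; the tetrasubstituted C2=C3 bond of the flavone and the four methyl ethers should be inert at 1 atm and room temperature.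

## Compound list

1 | 1,2,3-trimethoxybenzene | COc1cccc(OC)c1OC | starting material
2 | 1,5-dibromo-2,3,4-trimethoxybenzene | COc1c(Br)cc(Br)c(OC)c1OC | intermediate
3 | 2,2'-(4,5,6-trimethoxy-1,3-phenylene)bis(4,4,5,5-tetramethyl-1,3,2-dioxaborolane) | COc1c(B2OC(C)(C)C(C)(C)O2)cc(B2OC(C)(C)C(C)(C)O2)c(OC)c1OC | intermediate
4 | 4,5,6-trimethoxybenzene-1,3-diol | COc1c(O)cc(O)c(OC)c1OC | intermediate
5 | [(2,6-dihydroxy-3,4,5-trimethoxyphenyl)methylidene]dimethylammonium chloride | COc1c(O)c(C=[N+](C)C)c(O)c(OC)c1OC.[Cl-] | intermediate (not isolated)
6 | 2,6-dihydroxy-3,4,5-trimethoxybenzaldehyde | COc1c(O)c(C=O)c(O)c(OC)c1OC | intermediate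
7 | 2,6-bis(benzyloxy)-3,4,5-trimethoxybenzaldehyde | COc1c(OCc2ccccc2)c(C=O)c(OCc2ccccc2)c(OC)c1OC | intermediate
8 | 2,4-dihydroxybenzaldehyde | O=Cc1ccc(O)cc1O | starting material
9 | 2,4-bis(benzyloxy)benzaldehyde | O=Cc1ccc(OCc2ccccc2)cc1OCc1ccccc1 | intermediate
10 | 2,4-bis(benzyloxy)-1-ethynylbenzene | C#Cc1ccc(OCc2ccccc2)cc1OCc1ccccc1 | intermediate
11 | {[2,4-bis(benzyloxy)phenyl]ethynyl}lithium | [Li]C#Cc1ccc(OCc2ccccc2)cc1OCc1ccccc1 | intermediate (not isolated)
12 | 1-[2,6-bis(benzyloxy)-3,4,5-trimethoxyphenyl]-3-[2,4-bis(benzyloxy)phenyl]prop-2-yn-1-ol (racemic) | COc1c(OC)c(OCc2ccccc2)c(C(O)C#Cc2ccc(OCc3ccccc3)cc2OCc2ccccc2)c(OCc2ccccc2)c1OC | intermediate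
13 | 1-[2,6-bis(benzyloxy)-3,4,5-trimethoxyphenyl]-3-[2,4-bis(benzyloxy)phenyl]prop-2-yn-1-one | COc1c(OC)c(OCc2ccccc2)c(C(=O)C#Cc2ccc(OCc3ccccc3)cc2OCc2ccccc2)c(OCc2ccccc2)c1OC | intermediate
14 | 5-(benzyloxy)-2-[2,4-bis(benzyloxy)phenyl]-3-iodo-6,7,8-trimethoxy-4H-chromen-4-one | COc1c(OC)c(OCc2ccccc2)c2c(=O)c(I)c(-c3ccc(OCc4ccccc4)cc3OCc3ccccc3)oc2c1OC | intermediate
15 | {5-(benzyloxy)-2-[2,4-bis(benzyloxy)phenyl]-6,7,8-trimethoxy-4-oxo-4H-chromen-3-yl}magnesium chloride | COc1c(OC)c(OCc2ccccc2)c2c(=O)c([Mg]Cl)c(-c3ccc(OCc4ccccc4)cc3OCc3ccccc3)oc2c1OC | intermediate (not isolated)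
16 | dimethyl {5-(benzyloxy)-2-[2,4-bis(benzyloxy)phenyl]-6,7,8-trimethoxy-4-oxo-4H-chromen-3-yl}boronate | COc1c(OC)c(OCc2ccccc2)c2c(=O)c(B(OC)OC)c(-c3ccc(OCc4ccccc4)cc3OCc3ccccc3)oc2c1OC | intermediate (not isolated)
17 | 5-(benzyloxy)-2-[2,4-bis(benzyloxy)phenyl]-3-hydroxy-6,7,8-trimethoxy-4H-chromen-4-one | COc1c(OC)c(OCc2ccccc2)c2c(=O)c(O)c(-c3ccc(OCc4ccccc4)cc3OCc3ccccc3)oc2c1OC | intermediate
18 | 5-(benzyloxy)-2-[2,4-bis(benzyloxy)phenyl]-3,6,7,8-tetramethoxy-4H-chromen-4-one | COc1c(OC)c(OCc2ccccc2)c2c(=O)c(OC)c(-c3ccc(OCc4ccccc4)cc3OCc3ccccc3)oc2c1OC | intermediate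
19 | 2-(2,4-dihydroxyphenyl)-5-hydroxy-3,6,7,8-tetramethoxy-4H-chromen-4-one | COc1c(OC)c(O)c2c(=O)c(OC)c(-c3ccc(O)cc3O)oc2c1OC | target

## Step count and risks

Total step count: 13. Longest linear sequence: 11 steps (steps 1–5 and 8–13, from 1). The ring B branch (steps 6 and 7) joins at step 8.

Least certain steps:

**Step 10 (key step).** The most likely failures are electrophilic iodination of ring B in competition with alkyne activation, and plain addition of ICl across the triple bond without ring closure. The second arises because the carbonyl of the 2,6-disubstituted aryl ketone is twisted out of the ring plane and must rotate before the ether oxygen can reach the alkyne. The fallback makes O1–C2 by conjugate addition and C3–I by directed metalation. It sets out from 13. One ortho benzyl ether is removed by chelation-controlled cleavage with BCl3 (1 equiv, CH2Cl2, −78 °C) to give 1-[2-(benzyloxy)-6-hydroxy-3,4,5-trimethoxyphenyl]-3-[2,4-bis(benzyloxy)phenyl]prop-2-yn-1-one F1. K2CO3 in acetone closes ring C by 6-endo-dig oxa-Michael addition to 5-(benzyloxy)-2-[2,4-bis(benzyloxy)phenyl]-6,7,8-trimethoxy-4H-chromen-4-one F2. Deprotonation at C3 with LiN(iPr)2 in THF at −78 °C gives the 3-lithio flavone F3, and quenching with I2 returns to the route at 14.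

**Step 11.** The risks are addition of the isopropylmagnesium reagent to C2 or C4 of the pyranone before exchange is complete, protonation of the alkenylmagnesium (net loss of iodine), and over-oxidation of the electron-rich flavonol during the peroxide stage. The fallback replaces metalation by a copper-mediated C–O coupling. From 14, CuI, 3,4,7,8-tetramethyl-1,10-phenanthroline, Cs2CO3 and methanol in toluene at 110 °C (Ullmann-type etherification) would exchange iodide for methoxide and come back to the route at 18, bypassing 17. This coupling is less well precedented at C3 of a flavone than on simple aryl iodides and is therefore held in reserve.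

**Step 2.** The second borylation may stall, and protodebromination of the electron-rich ring may compete. The fallback forms the C–O bonds directly. From 2, palladium-catalysed hydroxylation with KOH (Pd2(dba)3, t-BuXPhos, 1,4-dioxane/H2O, 100 °C, acidification under argon) would give 4 and rejoin the route there, without 3.

**Step 4.** Resorcinol 4 may degrade oxidatively during handling, and O-formylation or O-phosphorylation may consume reagent while C-attack at the doubly flanked carbon is slow. The fallback introduces the formyl carbon by halogen–metal exchange on a protected ring. From 4, benzylation (BnBr, K2CO3, DMF) gives 1,5-bis(benzyloxy)-2,3,4-trimethoxybenzene F4. Bromination of the only free ring position with NBS gives 1,3-bis(benzyloxy)-2-bromo-4,5,6-trimethoxybenzene F5. Bromine–lithium exchange with n-BuLi in THF at −78 °C gives [2,6-bis(benzyloxy)-3,4,5-trimethoxyphenyl]lithium F6. Quenching with DMF returns to the route at 7, bypassing 5 and 6.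

## Further compounds

F1 | step 10 | 1-[2-(benzyloxy)-6-hydroxy-3,4,5-trimethoxyphenyl]-3-[2,4-bis(benzyloxy)phenyl]prop-2-yn-1-one | COc1c(OC)c(OCc2ccccc2)c(C(=O)C#Cc2ccc(OCc3ccccc3)cc2OCc2ccccc2)c(O)c1OC
F2 | step 10 | 5-(benzyloxy)-2-[2,4-bis(benzyloxy)phenyl]-6,7,8-trimethoxy-4H-chromen-4-one | COc1c(OC)c(OCc2ccccc2)c2c(=O)cc(-c3ccc(OCc4ccccc4)cc3OCc3ccccc3)oc2c1OC
F3 | step 10 | {5-(benzyloxy)-2-[2,4-bis(benzyloxy)phenyl]-6,7,8-trimethoxy-4-oxo-4H-chromen-3-yl}lithium | COc1c(OC)c(OCc2ccccc2)c2c(=O)c([Li])c(-c3ccc(OCc4ccccc4)cc3OCc3ccccc3)oc2c1OC
F0 | step 11 | none | none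
F0 | step 2 | none | none
F4 | step 4 | 1,5-bis(benzyloxy)-2,3,4-trimethoxybenzene | COc1c(OCc2ccccc2)cc(OCc2ccccc2)c(OC)c1OC
F5 | step 4 | 1,3-bis(benzyloxy)-2-bromo-4,5,6-trimethoxybenzene | COc1c(OCc2ccccc2)c(Br)c(OCc2ccccc2)c(OC)c1OC
F6 | step 4 | [2,6-bis(benzyloxy)-3,4,5-trimethoxyphenyl]lithium | COc1c(OCc2ccccc2)c([Li])c(OCc2ccccc2)c(OC)c1OC
A1 | alternative 1 | 2-iodo-4,5,6-trimethoxybenzene-1,3-diol | COc1c(O)c(I)c(O)c(OC)c1OC
A2 | alternative 1 | 2-[2,4-bis(benzyloxy)phenyl]-5-hydroxy-6,7,8-trimethoxy-4H-chromen-4-one | COc1c(OC)c(O)c2c(=O)cc(-c3ccc(OCc4ccccc4)cc3OCc3ccccc3)oc2c1OC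
A3 | alternative 2 | 3-(benzyloxy)-2-bromo-4,5,6-trimethoxyphenol | COc1c(O)c(Br)c(OCc2ccccc2)c(OC)c1OC
A4 | alternative 2 | 7-(benzyloxy)-4-[3-(benzyloxy)-2-bromo-4,5,6-trimethoxyphenoxy]-3-methoxy-2H-chromen-2-one | COc1c(Oc2c(Br)c(OCc3ccccc3)c(OC)c(OC)c2OC)c2ccc(OCc3ccccc3)cc2oc1=O
A5 | alternative 2 | 5-(benzyloxy)-2-[4-(benzyloxy)-2-hydroxyphenyl]-3,6,7,8-tetramethoxy-4H-chromen-4-one | COc1c(OC)c(OCc2ccccc2)c2c(=O)c(OC)c(-c3ccc(OCc4ccccc4)cc3O)oc2c1OC
A6 | alternative 3 | ethyl 3-[2,4-bis(benzyloxy)phenyl]-2-methoxy-3-oxopropanoate (racemic) | CCOC(=O)C(OC)C(=O)c1ccc(OCc2ccccc2)cc1OCc1ccccc1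
A7 | alternative 3 | 2-[2,4-bis(benzyloxy)phenyl]-5-hydroxy-3,6,7,8-tetramethoxy-4H-chromen-4-one | COc1c(OC)c(O)c2c(=O)c(OC)c(-c3ccc(OCc4ccccc4)cc3OCc3ccccc3)oc2c1OC
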